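The ratio of incoming ligand to starting complex charged falls from 11.0 in east to 0.367 in south-west, and the examination starts there.

common to all: incoming ligand 0.440 M; time 30 h
- east: starting complex 0.040 M
- north-east: starting complex 0.12 M
- north-west: starting complex 0.40 M
- south-west: starting complex 1.2 M

1. [complex with four exchanged] (only what is free in solution) at the end for east, north-east, north-west, south-west, in this order
2. how that number moves from the first to the last of them (rises, then falls / falls all the way / rises all the way / hardly changes / falls, then rises)

- complex with four exchanged is meant together with its idle adduct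
- the concentration of complex with four exchanged that is asked is that of its free form alone
- "hardly changes" means that all values lie within two and a half points (for a concentration: within two and a half percent of the largest)
- run time (east): 30 h

    starting complex + incoming ligand ⇌ leaving ligand + complex with one exchanged (K1 = 0.79, k1 = 2.0 × 10⁻⁵ M⁻¹ s⁻¹)
    complex with one exchanged + incoming ligand ⇌ leaving ligand + complex with two exchanged (K2 = 1.0, k2 = 4.1 × 10⁻⁵ M⁻¹ s⁻¹)
    complex with two exchanged + incoming ligand ⇌ leaving ligand + complex with three exchanged (K3 = 8.2, k3 = 7.7 × 10⁻⁶ M⁻¹ s⁻¹)
    complex with three exchanged + incoming ligand ⇌ leaving ligand + complex with four exchanged (K4 = 24, k4 = 3.4 × 10⁻⁶ M⁻¹ s⁻¹)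
    complex with four exchanged + incoming ligand ⇌ idle adduct, settled at all times (K5 = 3.6 M⁻¹)

**Why is free complex with four exchanged a trace?** It stands at the end of a chain. At the east charge, the forward half-lives are 22 h, 11 h, 57 h and 130 h, and the last is longer than the run of 30 h.

**How much gets through?** Early in a chain, the share of the charge past every exchange is the chain number 0.00456: the product of the forward constants, times charged [incoming ligand] and time, each to the power 4, over 4 factorial. In powers of ten that is −2.34.

**But the ligand does not stay at its charge?** No. Starting complex consumes it, roughly pseudo-first-order, with exponent a = k1·[starting complex]·t. That gives 0.0864 in east, 0.259 in north-east, 0.864 in north-west and 2.59 in south-west. The mean ligand fraction, (1 − e^−a)/a, is then 0.958, 0.881, 0.670 and 0.357. It enters the chain number to the power 4.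

**And the adduct?** Free complex is the total divided by 1 + K5[incoming ligand], taken at the end: 2.45, 2.22, 1.67 and 1.12.

**Which wins, charge or ligand?** From east to north-west, the charge gains 1.00 powers of ten, the ligand costs 0.621 and the adduct returns 0.166. From north-west to south-west, the charge gains 0.477, the ligand costs 1.09 and the adduct returns 0.173.

**Your numbers?** Charge times chain number times m to the power 4, over the adduct divisor, gives 6.27 × 10⁻⁵ M, 1.48 × 10⁻⁴ M, 2.20 × 10⁻⁴ M and 7.94 × 10⁻⁵ M. So the row rises, then falls.

The forecast, which differs from my shape, gave 2.200 × 10⁻⁵ M, 3.200 × 10⁻⁵ M, 5.000 × 10⁻⁵ M and 5.500 × 10⁻⁵ M, rises all the way, holding that “Larger charges supply more intermediate but use up the incoming ligand”.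

The flask gives 3.27 × 10⁻⁵ M, 7.74 × 10⁻⁵ M, 1.21 × 10⁻⁴ M and 7.09 × 10⁻⁵ M: the row rises, then falls, turning at 0.40 M.

The estimate from the chain number 0.00456 stands 1.92 times above the east value and 1.12 times above the south-west value. In east, the first exchange had half of its turnover up to the end behind it by 11.2 h, and at the end incoming ligand stood at 91.1% of its charge, with complex with two exchanged at 29.8% and complex with three exchanged at 4.39%. In south-west, incoming ligand was down to 32.2% of its charge by 15.0 h and 23.1% at the end, while starting complex stood at 77.4% and complex with three exchanged at 0.384%.

(The numbers of this flask belong to no real substance; the result is computed.)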